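Ring A is disconnected across C4a–C5 and C8–C8a. Its four contiguous oxygen-bearing carbons C5–C8 map onto the four carbons of dimethyl squarate, while C4a and C8a are the C5–H and C6 carbons of a preformed 2-aryl-3-alkoxy-4-pyranone (rings C and B). Heating a 4-hydroxy-4-(pyranon-6-yl)-2,3-dimethoxycyclobutenone opens the four-membered ring to a dienylketene that closes onto the pyranone C5–H. This forges C4a–C5 and the hexasubstituted benzene ring as a 5,8-hydroquinone in one operation. The precursor is the 1,2-adduct of the C6-lithiated, MOM-protected 3-hydroxy-2-(4-methoxyphenyl)-4-pyranone with dimethyl squarate.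

Key step: step 5

Assumption: the target is achiral; the carbinol centre of 8 and C4a of 10 are formed racemic and disappear in step 5, so no stereocontrol is needed anywhere.

Step 1
Reactants: 1 3-hydroxy-4H-pyran-4-one (pyromeconic acid)
Product: 2 2-bromo-3-hydroxy-4H-pyran-4-one
Conditions: NBS (1.0 equiv), MeCN, 0 °C to rt
Reagents that add atoms: N-bromosuccinimide, O=C1CCC(=O)N1Br
Why: Electrophilic α-bromination of the enol should occur at C2, the carbon ortho to the hydroxyl and next to the ring oxygen, which is where 3-hydroxy-4-pyranones such as kojic acid take up electrophiles, whereas C5 and C6 lack this enol activation.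

Step 2
Reactants: 2 2-bromo-3-hydroxy-4H-pyran-4-one
Product: 3 2-bromo-3-(methoxymethoxy)-4H-pyran-4-one
Conditions: MOMCl, i-Pr2NEt, CH2Cl2, 0 °C to rt
Reagents that add atoms: chloromethyl methyl ether, COCCl
Why: O-Alkylation (Williamson type) of the acidic enol with MOMCl under a non-nucleophilic amine masks the 3-hydroxyl as an acetal that tolerates the Pd(PPh3)4 coupling, LiTMP, heat and K2CO3 and is removed by acid at the end.

Step 3
Reactants: 3 2-bromo-3-(methoxymethoxy)-4H-pyran-4-one; 4 (4-methoxyphenyl)boronic acid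
Product: 5 3-(methoxymethoxy)-2-(4-methoxyphenyl)-4H-pyran-4-one
Conditions: Pd(PPh3)4 (5 mol %), K2CO3, 1,4-dioxane/H2O, 85 °C
Reagents that add atoms: none
Why: Suzuki–Miyaura coupling, in which the C2–Br bond of the vinylogous acyl bromide adds readily to zerovalent palladium and transmetalation with the arylboronate followed by reductive elimination installs ring B.

Step 4
Reactants: 5 3-(methoxymethoxy)-2-(4-methoxyphenyl)-4H-pyran-4-one; 6 dimethyl squarate
Product: 8 4-hydroxy-2,3-dimethoxy-4-[5-(methoxymethoxy)-6-(4-methoxyphenyl)-4-oxo-4H-pyran-2-yl]cyclobut-2-en-1-one (racemic), via 6-lithiopyranone 7 (not isolated)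
Conditions: LiTMP (from TMPH, n-BuLi), THF, −78 °C; cannulate into 6, THF, −78 °C; aq. NH4Cl
Reagents that add atoms: none
Why: Deprotonative lithiation by the hindered, non-nucleophilic amide should take place at C6–H, the vinyl C–H next to the ring oxygen that is the kinetically acidic site of chromones and 4-pyridones, and the vinyllithium then adds 1,2 to one of the two equivalent ketone carbonyls of the squarate to give the racemic tertiary carbinol.

Step 5
Reactants: 8 4-hydroxy-2,3-dimethoxy-4-[5-(methoxymethoxy)-6-(4-methoxyphenyl)-4-oxo-4H-pyran-2-yl]cyclobut-2-en-1-one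
Product: 11 5,8-dihydroxy-6,7-dimethoxy-3-(methoxymethoxy)-2-(4-methoxyphenyl)-4H-chromen-4-one, via dienylketene 9 (not isolated), via 4a-H dienone 10 (not isolated)
Conditions: PhMe (degassed), 110 °C, Ar; crude product kept under Ar
Reagents that add atoms: none
Why: Thermal conrotatory 4π opening of the cyclobutenone C1–C4 bond gives hydroxy-dienylketene 9, and disrotatory 6π electrocyclization joins the ketene carbon to the pyranone C5–H carbon (the C4a–C5 bond) to give dienone 10, whose doubly activated C4a–H tautomerizes to the aromatic hydroquinone. The closest known reaction is the Moore ring expansion of 4-alkenyl- and 4-aryl-4-hydroxycyclobutenones from squarates to hydroquinones. Ring A closes as a six-membered carbocycle by 6π electrocyclic closure in which the pyranone C5=C6 bond serves as the terminal alkene; no stereocentre is created and the racemic carbinol centre of 8 is destroyed. The step needs outward rotation of the hydroxyl, so that the pyranonyl group ends up cis to the ketene, and C–C closure in preference to lactonization by the enol oxygen. The donor hydroxyl secures the former by torquoselectivity, and the nucleophilic α-carbon C5 of the vinylogous ester, the only CH flanking C6, is matched to the electrophilic ketene carbon.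

Step 6
Reactants: 11 5,8-dihydroxy-6,7-dimethoxy-3-(methoxymethoxy)-2-(4-methoxyphenyl)-4H-chromen-4-one
Product: 12 5,6,7,8-tetramethoxy-3-(methoxymethoxy)-2-(4-methoxyphenyl)-4H-chromen-4-one
Conditions: Me2SO4 (excess), K2CO3, acetone (degassed), reflux, Ar
Reagents that add atoms: dimethyl sulfate, COS(=O)(=O)OC
Why: Williamson O-methylation of both phenoxides, in which prolonged reflux with excess reagent should also cap the hydrogen-bonded 5-OH and exclusion of air keeps the hydroquinone from oxidizing before it is methylated.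

Step 7
Reactants: 12 5,6,7,8-tetramethoxy-3-(methoxymethoxy)-2-(4-methoxyphenyl)-4H-chromen-4-one
Product: 13 3-hydroxy-5,6,7,8-tetramethoxy-2-(4-methoxyphenyl)-4H-chromen-4-one
Conditions: 3 M aq. HCl (cat.), MeOH, 50 °C
Reagents that add atoms: none
Why: Acid-catalysed acetal exchange with methanol cleaves the MOM ether, whereas the aryl methyl ethers, including the 5-OMe peri to the carbonyl, are inert to dilute protic acid.

Compound list
1 | 3-hydroxy-4H-pyran-4-one (pyromeconic acid) | O=c1ccocc1O | starting material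
2 | 2-bromo-3-hydroxy-4H-pyran-4-one | O=c1ccoc(Br)c1O | intermediate
3 | 2-bromo-3-(methoxymethoxy)-4H-pyran-4-one | COCOc1c(Br)occc1=O | intermediate
4 | (4-methoxyphenyl)boronic acid | COc1ccc(B(O)O)cc1 | starting material
5 | 3-(methoxymethoxy)-2-(4-methoxyphenyl)-4H-pyran-4-one | COCOc1c(-c2ccc(OC)cc2)occc1=O | intermediate
6 | dimethyl squarate (3,4-dimethoxycyclobut-3-ene-1,2-dione) | COC1=C(OC)C(=O)C1=O | starting material
7 | [5-(methoxymethoxy)-6-(4-methoxyphenyl)-4-oxo-4H-pyran-2-yl]lithium (not isolated) | [Li]c1cc(=O)c(OCOC)c(-c2ccc(OC)cc2)o1 | intermediate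
8 | 4-hydroxy-2,3-dimethoxy-4-[5-(methoxymethoxy)-6-(4-methoxyphenyl)-4-oxo-4H-pyran-2-yl]cyclobut-2-en-1-one (racemic) | COCOc1c(-c2ccc(OC)cc2)oc(C2(O)C(OC)=C(OC)C2=O)cc1=O | intermediate
9 | (3Z)-4-hydroxy-2,3-dimethoxy-4-[5-(methoxymethoxy)-6-(4-methoxyphenyl)-4-oxo-4H-pyran-2-yl]buta-1,3-dien-1-one (pyranonyl cis to the ketenyl carbon; not isolated) | COCOc1c(-c2ccc(OC)cc2)oc(/C(O)=C(OC)\C(OC)=C=O)cc1=O | intermediate
10 | 8-hydroxy-6,7-dimethoxy-3-(methoxymethoxy)-2-(4-methoxyphenyl)-4aH-chromene-4,5-dione (racemic at C4a; not isolated) | COCOC1=C(c2ccc(OC)cc2)OC2=C(O)C(OC)=C(OC)C(=O)C2C1=O | intermediate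
11 | 5,8-dihydroxy-6,7-dimethoxy-3-(methoxymethoxy)-2-(4-methoxyphenyl)-4H-chromen-4-one | COCOc1c(-c2ccc(OC)cc2)oc2c(O)c(OC)c(OC)c(O)c2c1=O | intermediate
12 | 5,6,7,8-tetramethoxy-3-(methoxymethoxy)-2-(4-methoxyphenyl)-4H-chromen-4-one | COCOc1c(-c2ccc(OC)cc2)oc2c(OC)c(OC)c(OC)c(OC)c2c1=O | intermediate
13 | 3-hydroxy-5,6,7,8-tetramethoxy-2-(4-methoxyphenyl)-4H-chromen-4-one | COc1ccc(-c2oc3c(OC)c(OC)c(OC)c(OC)c3c(=O)c2O)cc1 | target

Total step count: 7. Longest linear sequence: 7 steps (1 to 13); compounds 4 and 6 enter as purchased materials.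

Steps most likely to fail

Step 5. The hydroxyl may rotate inward to some extent during ring opening, or the enol oxygen may capture the ketene faster than C5 does, so that a butenolide forms and ring A does not; the free hydroquinone may also be oxidized at the reaction temperature. The fallback sets out from 8. O-Methylation of the tertiary carbinol (MeI, Ag2O, K2CO3, MeCN, rt) should give 2,3,4-trimethoxy-4-[5-(methoxymethoxy)-6-(4-methoxyphenyl)-4-oxo-4H-pyran-2-yl]cyclobut-2-en-1-one F1. With no free hydroxyl, lactonization is impossible, and thermolysis (PhMe, 110 °C) should pass through the methoxy-dienylketene (3Z)-2,3,4-trimethoxy-4-[5-(methoxymethoxy)-6-(4-methoxyphenyl)-4-oxo-4H-pyran-2-yl]buta-1,3-dien-1-one F2 and 6,7,8-trimethoxy-3-(methoxymethoxy)-2-(4-methoxyphenyl)-4aH-chromene-4,5-dione F3. Tautomerization should then give the air-stable monophenol 5-hydroxy-6,7,8-trimethoxy-3-(methoxymethoxy)-2-(4-methoxyphenyl)-4H-chromen-4-one F4. Methylation of its 5-OH (Me2SO4, K2CO3, acetone, reflux) comes back to the route at 12.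

Step 4. Deprotonation may compete at C5 under direction by the carbonyl, and the lithiated pyranone may add to not yet lithiated pyranone or decompose before it meets the squarate. The fallback sets out from 5. Zincation with the carbonyl complexed (TMPZnCl·LiCl, MgCl2, THF, −30 °C to rt), the conditions under which chromones are metalated next to the ring oxygen, should give the stable [5-(methoxymethoxy)-6-(4-methoxyphenyl)-4-oxo-4H-pyran-2-yl]zinc chloride F5. Iodine should convert it into 6-iodo-3-(methoxymethoxy)-2-(4-methoxyphenyl)-4H-pyran-4-one F6, an isolable compound from which any C5 isomer can be removed. Iodine–magnesium exchange (i-PrMgCl·LiCl, THF, −78 °C) should then give [5-(methoxymethoxy)-6-(4-methoxyphenyl)-4-oxo-4H-pyran-2-yl]magnesium chloride F7 in the absence of free amide and of unmetalated pyranone. Its addition to 6 at −78 °C, followed by an aq. NH4Cl quench, comes back to the route at 8.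

Step 6. Air oxidation of the electron-rich hydroquinone dianion to the 5,8-quinone under basic conditions and sluggish methylation of the hydrogen-bonded 5-OH may leave mixtures. The fallback sets out from 11. Deliberate oxidation (Ag2O, Et2O, rt) should give the stable, purifiable quinone 6,7-dimethoxy-3-(methoxymethoxy)-2-(4-methoxyphenyl)-4H-chromene-4,5,8-trione F8. Reductive methylation (Na2S2O4, then Me2SO4, KOH, Bu4NBr, THF/H2O, Ar) should reduce it back to 11 in the flask and methylate both oxygens under stronger phase-transfer conditions, coming back to the route at 12.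

Further compounds
F1 | step 5 | 2,3,4-trimethoxy-4-[5-(methoxymethoxy)-6-(4-methoxyphenyl)-4-oxo-4H-pyran-2-yl]cyclobut-2-en-1-one (racemic) | COCOc1c(-c2ccc(OC)cc2)oc(C2(OC)C(OC)=C(OC)C2=O)cc1=O
F2 | step 5 | (3Z)-2,3,4-trimethoxy-4-[5-(methoxymethoxy)-6-(4-methoxyphenyl)-4-oxo-4H-pyran-2-yl]buta-1,3-dien-1-one | COCOc1c(-c2ccc(OC)cc2)oc(/C(OC)=C(OC)\C(OC)=C=O)cc1=O
F3 | step 5 | 6,7,8-trimethoxy-3-(methoxymethoxy)-2-(4-methoxyphenyl)-4aH-chromene-4,5-dione (racemic at C4a) | COCOC1=C(c2ccc(OC)cc2)OC2=C(OC)C(OC)=C(OC)C(=O)C2C1=O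
F4 | step 5 | 5-hydroxy-6,7,8-trimethoxy-3-(methoxymethoxy)-2-(4-methoxyphenyl)-4H-chromen-4-one | COCOc1c(-c2ccc(OC)cc2)oc2c(OC)c(OC)c(OC)c(O)c2c1=O
F5 | step 4 | [5-(methoxymethoxy)-6-(4-methoxyphenyl)-4-oxo-4H-pyran-2-yl]zinc chloride | Cl[Zn]c1cc(=O)c(OCOC)c(-c2ccc(OC)cc2)o1
F6 | step 4 | 6-iodo-3-(methoxymethoxy)-2-(4-methoxyphenyl)-4H-pyran-4-one | COCOc1c(-c2ccc(OC)cc2)oc(I)cc1=O
F7 | step 4 | [5-(methoxymethoxy)-6-(4-methoxyphenyl)-4-oxo-4H-pyran-2-yl]magnesium chloride | Cl[Mg]c1cc(=O)c(OCOC)c(-c2ccc(OC)cc2)o1
F8 | step 6 | 6,7-dimethoxy-3-(methoxymethoxy)-2-(4-methoxyphenyl)-4H-chromene-4,5,8-trione | COCOC1=C(c2ccc(OC)cc2)OC2=C(C1=O)C(=O)C(OC)=C(OC)C2=O
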